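**Retrosynthetic overview**

1. The only ring, the 28-membered pentaene lactone (C1–C27 plus the ring oxygen), is opened at C17–C18 (Suzuki–Miyaura macrocyclisation, step 33) and at the C1–O–C27 ester (Yamaguchi esterification). This gives a C1–C17 iodoalkene acid and a C18–C28 tetraenylboronate.
2. In the acid, C2/C3 come from an Evans butanoate syn-aldol on the C3 aldehyde, and C16=C17–iodine from a Takai olefination of the C16 aldehyde (unmasked from a pivalate).
3. The strategy rests on carbinols C5 and C9, which are 1,5-anti across the unfunctionalised methylenes C6–C8. Bonds C5–C6 and C8–C9 are cut to aldehyde X (C3–C5), a C6–C8 allenylboronate and aldehyde Y (C9–C16), joined by a one-pot double allylboration.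
4. Y comes from 2-oxoethyl pivalate by (Z)-crotylboration (C14, C15) and two ozonolysis/allylboration rounds (C13, C11). The C18–C28 piece comes from (2R,3R)-2,3-dimethyloxirane (C26, C27), acetylide, a bromodienal and a chromium-mediated borylative olefination.

Key step: step 15

**Remarks and assumptions**

- Locants C1–C28 are those of the macrolide (C1 lactone carbonyl, C27 lactone carbinol, C28 its methyl). Target configuration: 2S,3R,5S,9S,11S,13R,14R,15R,26R,27R, all-E pentaene C16–C25.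
- Abbreviations: TBS = tert-butyldimethylsilyl, PMB = 4-methoxybenzyl, Piv = pivaloyl, Ipc = isopinocampheyl (dIpc from (+)-α-pinene, lIpc from (−)-α-pinene), pin = pinacolato.
- The three-carbon linchpin is used as the neopentyl glycol ester of allenylboronic acid. With an unhindered six-membered boronate the α-substituent of the intermediate allylboronate can sit equatorial in the second allylboration (E alkene, 1,5-anti); hindered diol esters push it toward axial (Z, 1,5-syn).
- (2R,3R)-2,3-Dimethyloxirane, glutaconaldehyde potassium salt and solutions of both enantiomers of B-allyldiisopinocampheylborane are taken as purchasable. Crystalline (dIpc)2BH is made beforehand from (+)-α-pinene and BH3·SMe2 and used as a reagent.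

**Route**

Step 1
Reactants: 1 propane-1,3-diol
Product: 2 3-[(4-methoxybenzyl)oxy]propan-1-ol
Conditions: NaH, THF/DMF, 0 °C; PMBCl, Bu4NI (cat.), rt (diol 3 equiv)
Reagents that add atoms: 4-methoxybenzyl chloride, COc1ccc(CCl)cc1
Why: Williamson ether synthesis on the monoalkoxide with the diol in excess should give mainly the mono-PMB ether, and no stereocentre is involved.

Step 2
Reactants: 2 3-[(4-methoxybenzyl)oxy]propan-1-ol
Product: 3 3-[(4-methoxybenzyl)oxy]propanal (aldehyde X; C3–C5)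
Conditions: Dess–Martin periodinane, NaHCO3, CH2Cl2, 0 °C → rt
Reagents that add atoms: none
Why: Dess–Martin oxidation takes the primary alcohol to the aldehyde without over-oxidation and leaves the PMB ether intact.

Step 3
Reactants: 4 ethane-1,2-diol
Product: 5 2-hydroxyethyl pivalate
Conditions: PivCl (1 equiv), pyridine, CH2Cl2, 0 °C (diol 4 equiv)
Reagents that add atoms: pivaloyl chloride, CC(C)(C)C(=O)Cl
Why: Acylation of the diol used in excess with one equivalent of pivaloyl chloride should give the monoester, the bulk of which later slows 1,2-acyl migration.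

Step 4
Reactants: 5 2-hydroxyethyl pivalate
Product: 6 2-oxoethyl pivalate
Conditions: Dess–Martin periodinane, NaHCO3, CH2Cl2, rt; used at once
Reagents that add atoms: none
Why: Dess–Martin oxidation under bicarbonate buffering gives the α-acyloxy aldehyde, which is used at once because it hydrates and oligomerises on standing.

Step 5
Reactants: 6 2-oxoethyl pivalate; 7 (Z)-but-2-ene
Product: 10 (2S,3R)-2-hydroxy-3-methylpent-4-en-1-yl pivalate, via (Z)-but-2-enylpotassium 8 (not isolated), via (Z)-crotylbis(isopinocampheyl)borane 9 (not isolated)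
Conditions: KOtBu, nBuLi, THF, −78 → −45 °C; (−)-Ipc2BOMe [(dIpc)2BOMe], −78 °C; BF3·OEt2; 6, −78 °C; pH 7 phosphate buffer, MeOH, 30% H2O2, 0 °C → rt
Reagents that add atoms: none
Why: Brown asymmetric crotylboration, in which metalation of (Z)-but-2-ene keeps the Z geometry, the (Z)-crotylborane adds through a closed chair transition state so that the Z geometry gives the 14,15-syn pair, the isopinocampheyl groups from (+)-α-pinene select the aldehyde face that gives the carbinol configuration needed at C15 (2S in 10), and the buffered peroxide work-up avoids pivalate migration.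

Step 6
Reactants: 10 (2S,3R)-2-hydroxy-3-methylpent-4-en-1-yl pivalate
Product: 11 (2S,3R)-2-[(tert-butyldimethylsilyl)oxy]-3-methylpent-4-en-1-yl pivalate
Conditions: TBSOTf, 2,6-lutidine, CH2Cl2, −78 → 0 °C
Reagents that add atoms: tert-butyldimethylsilyl triflate, CC(C)(C)[Si](C)(C)OS(=O)(=O)C(F)(F)F
Why: Silylation with the silyl triflate and a hindered pyridine base is fast at low temperature and is not basic enough to move the neighbouring pivalate.

Step 7
Reactants: 11 (2S,3R)-2-[(tert-butyldimethylsilyl)oxy]-3-methylpent-4-en-1-yl pivalate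
Product: 13 (2S,3S)-2-[(tert-butyldimethylsilyl)oxy]-3-methyl-4-oxobutyl pivalate (C13–C16 aldehyde), via ozonide 12 (not isolated)
Conditions: O3, CH2Cl2, −78 °C; PPh3, −78 °C → rt; used crude
Reagents that add atoms: ozone, [O-][O+]=O
Why: Ozonolysis with reductive work-up by PPh3 cleaves the terminal alkene to the α-methyl aldehyde under neutral conditions, so that C14 should not epimerise if the aldehyde is used directly.

Step 8
Reactants: 13 (2S,3S)-2-[(tert-butyldimethylsilyl)oxy]-3-methyl-4-oxobutyl pivalate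
Product: 14 (2S,3R,4R)-2-[(tert-butyldimethylsilyl)oxy]-4-hydroxy-3-methylhept-6-en-1-yl pivalate (13-OH; 13,14-anti; 14,15-syn)
Conditions: (lIpc)2B-allyl (from (−)-α-pinene), Et2O, −78 °C; pH 7 buffer, MeOH, 30% H2O2, 0 °C → rt
Reagents that add atoms: B-allylbis(isopinocampheyl)borane from (−)-α-pinene, C=CCB([C@H]1C[C@H]2C[C@H](C2(C)C)[C@@H]1C)[C@H]1C[C@H]2C[C@H](C2(C)C)[C@@H]1C
Why: Brown allylboration under reagent control, in which the allylborane from (−)-α-pinene transfers allyl through a chair transition state to the aldehyde face that gives the 13R carbinol, anti to the C14 methyl group, the isopinocampheyl groups being expected to override the small Felkin preference of the α-methyl aldehyde.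

Step 9
Reactants: 14 (2S,3R,4R)-2-[(tert-butyldimethylsilyl)oxy]-4-hydroxy-3-methylhept-6-en-1-yl pivalate
Product: 15 C11–C16 alkene (16-OPiv; 13,15-bis-OTBS; 14-Me; terminal alkene at C11)
Conditions: TBSOTf, 2,6-lutidine, CH2Cl2, −78 → 0 °C
Reagents that add atoms: tert-butyldimethylsilyl triflate, CC(C)(C)[Si](C)(C)OS(=O)(=O)C(F)(F)F
Why: Silylation of the secondary C13 alcohol with the silyl triflate protects it for the next chain extension without disturbing the ester.

Step 10
Reactants: 15 C11–C16 alkene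
Product: 17 C11–C16 aldehyde (16-OPiv; 13,15-bis-OTBS; 14-Me; C11 aldehyde), via ozonide 16 (not isolated)
Conditions: O3, CH2Cl2, −78 °C; PPh3, −78 °C → rt
Reagents that add atoms: ozone, [O-][O+]=O
Why: Ozonolysis with reductive work-up shortens the allyl group to the β-silyloxy aldehyde under neutral conditions that should not cause β-elimination.

Step 11
Reactants: 17 C11–C16 aldehyde
Product: 18 C9–C16 homoallylic alcohol (16-OPiv; 13,15-bis-OTBS; 14-Me; 11-OH; 11,13-anti)
Conditions: (dIpc)2B-allyl (from (+)-α-pinene), Et2O, −78 °C; pH 7 buffer, MeOH, 30% H2O2, 0 °C → rt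
Reagents that add atoms: B-allylbis(isopinocampheyl)borane from (+)-α-pinene, C=CCB([C@@H]1C[C@@H]2C[C@@H](C2(C)C)[C@H]1C)[C@@H]1C[C@@H]2C[C@@H](C2(C)C)[C@H]1C
Why: Brown allylboration with the enantiomeric reagent from (+)-α-pinene sets the 11S carbinol, 1,3-anti to the C13 silyl ether, by reagent control through a chair transition state, β-silyloxy aldehydes showing little bias of their own toward allylboranes.

Step 12
Reactants: 18 C9–C16 homoallylic alcohol
Product: 19 C9–C16 alkene (16-OPiv; 11,13,15-tris-OTBS; 14-Me; terminal alkene at C9)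
Conditions: TBSOTf, 2,6-lutidine, CH2Cl2, −78 → 0 °C
Reagents that add atoms: tert-butyldimethylsilyl triflate, CC(C)(C)[Si](C)(C)OS(=O)(=O)C(F)(F)F
Why: Silylation of the C11 alcohol with the silyl triflate completes the protection of the C11–C15 triol array.

Step 13
Reactants: 19 C9–C16 alkene
Product: 21 aldehyde Y (C9–C16; 16-OPiv; 11,13,15-tris-OTBS; 14-Me; C9 aldehyde), via ozonide 20 (not isolated)
Conditions: O3, CH2Cl2, −78 °C; PPh3, −78 °C → rt
Reagents that add atoms: ozone, [O-][O+]=O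
Why: Ozonolysis with reductive work-up gives the β-silyloxy aldehyde for the fragment union under neutral conditions.

Step 14
Reactants: 22 3-bromoprop-1-yne
Product: 25 5,5-dimethyl-2-(propa-1,2-dien-1-yl)-1,3,2-dioxaborinane, via allenylmagnesium bromide 23 (not isolated), via allenylboronic acid 24 (not isolated)
Conditions: Mg, HgCl2 (cat.), Et2O, 0 °C; B(OMe)3, −78 °C; 1 M HCl; 2,2-dimethylpropane-1,3-diol, MgSO4, Et2O, rt; distil
Reagents that add atoms: trimethyl borate, COB(OC)OC; 2,2-dimethylpropane-1,3-diol, OCC(C)(C)CO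
Why: Propargyl bromide forms allenylmagnesium bromide, which is borylated by trimethyl borate to the allenylboron species, and hydrolysis then condensation with the diol gives the allenylboronate as an unhindered six-membered ester, chosen so that the α-substituent of the later allylboronate can sit equatorial.

Step 15
Reactants: 3 aldehyde X; 25 5,5-dimethyl-2-(propa-1,2-dien-1-yl)-1,3,2-dioxaborinane; 21 aldehyde Y
Product: 28 C3–C16 (6E)-ene-5,9-diol (16-OPiv; 11,13,15-tris-OTBS; 14-Me; 3-OPMB; 5,9-anti), via γ-boryl allylborane 26 (not isolated), via β-boryloxy allylboronate 27 (not isolated)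
Conditions: (dIpc)2BH (1.0 equiv), 25 (1.05 equiv), Et2O, −25 → 0 °C; 3 (1.0 equiv), −78 °C, 3 h; 21 (0.75 equiv), −78 °C → rt, 24 h; pH 7 buffer, MeOH, 30% H2O2, 0 °C
Reagents that add atoms: none
Why: (dIpc)2BH hydroborates the terminal C=C of 25 with boron at CH2, and 1,3-boratropic equilibration gives the (E)-γ-boryl allylborane 26, which adds to aldehyde 3 at −78 °C through a chair transition state to form C5–C6 and the anti-β-boryloxy allylboronate 27; on warming, 27 adds to aldehyde 21 through a second chair to form C8–C9 while the double bond moves to C6=C7. The closest known reaction type is the one-pot double allylboration of two different aldehydes by an in situ γ-boryl allyldiisopinocampheylborane, which gives (E)-1,5-anti-pent-2-ene-1,5-diols; no ring is closed. C5 is set by the isopinocampheyl groups from (+)-α-pinene, which select the aldehyde face as in a Brown allylboration (R in 28, the 5S centre of the target once C6=C7 is saturated), and the E geometry of 26 sets the boron-bearing C6 anti to it. C9 (S) is set by chirality transfer from C6, because the α-substituent of 27 sits equatorial in the second chair, which gives the E alkene and the C9 carbinol 1,5-anti to C5. The step needs reagent control at C5, an E/1,5-anti relay to C9 and clean sequential use of the two aldehydes. These are secured by the isopinocampheyl groups, by the unhindered dioxaborinane that allows the equatorial α-substituent and should override the weak 1,3-bias of the C11 silyl ether of 21, and by the reactivity gap between the allylborane (reacts at −78 °C) and the allylboronate (reacts only on warming).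

Step 16
Reactants: 28 C3–C16 (6E)-ene-5,9-diol
Product: 29 C3–C16 5,9-diol (16-OPiv; 11,13,15-tris-OTBS; 14-Me; 3-OPMB)
Conditions: 2-nitrobenzenesulfonylhydrazide, Et3N, CH2Cl2, rt
Reagents that add atoms: none
Why: Diimide generated from the sulfonylhydrazide reduces the isolated disubstituted alkene by concerted syn transfer of two hydrogens and, unlike catalytic hydrogenation, cannot cleave the PMB ether or the allylic carbon–oxygen bonds, so C5 and C9 are untouched.

Step 17
Reactants: 29 C3–C16 5,9-diol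
Product: 30 C3–C16 pivalate (16-OPiv; 5,9,11,13,15-pentakis-OTBS; 14-Me; 3-OPMB)
Conditions: TBSOTf, 2,6-lutidine, CH2Cl2, 0 °C
Reagents that add atoms: tert-butyldimethylsilyl triflate, CC(C)(C)[Si](C)(C)OS(=O)(=O)C(F)(F)F
Why: Silylation of both secondary alcohols with the silyl triflate gives the uniformly protected polyol and blocks C5 and C9 before the chain ends are opened.

Step 18
Reactants: 30 C3–C16 pivalate
Product: 31 C3–C16 primary alcohol (16-OH; 5,9,11,13,15-pentakis-OTBS; 3-OPMB)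
Conditions: iBu2AlH, CH2Cl2, −78 °C; aq. potassium sodium tartrate
Reagents that add atoms: none
Why: Reductive cleavage of the pivalate by iBu2AlH at low temperature frees the C16 alcohol while the silyl and PMB ethers are inert to hydride.

Step 19
Reactants: 31 C3–C16 primary alcohol
Product: 32 C3–C16 aldehyde (C16 aldehyde; 5,9,11,13,15-pentakis-OTBS; 3-OPMB)
Conditions: Dess–Martin periodinane, NaHCO3, CH2Cl2, 0 °C → rt; used at once
Reagents that add atoms: none
Why: Dess–Martin oxidation gives the α-silyloxy aldehyde under buffered conditions that should not epimerise C15, and the aldehyde is used without storage.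

Step 20
Reactants: 32 C3–C16 aldehyde
Product: 33 C3–C17 (16E)-iodoalkene (5,9,11,13,15-pentakis-OTBS; 3-OPMB)
Conditions: CrCl2, CHI3, THF/1,4-dioxane, 0 °C → rt, dark
Reagents that add atoms: iodoform, IC(I)I
Why: Takai olefination, in which the geminal dichromium species from CrCl2 and iodoform adds to the aldehyde and eliminates to the E-iodoalkene under non-basic conditions, so that C15 keeps its configuration.

Step 21
Reactants: 33 C3–C17 (16E)-iodoalkene
Product: 34 C3–C17 iodoalkene primary alcohol (3-OH; 5,9,11,13,15-pentakis-OTBS)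
Conditions: DDQ, CH2Cl2/pH 7 buffer, 0 °C
Reagents that add atoms: none
Why: Oxidative cleavage of the PMB ether by DDQ proceeds by hydride abstraction from the electron-rich benzylic position and hydrolysis of the oxocarbenium ion, which leaves the silyl ethers and the iodoalkene intact.

Step 22
Reactants: 34 C3–C17 iodoalkene primary alcohol
Product: 35 C3–C17 iodoalkene aldehyde (C3 aldehyde; 5,9,11,13,15-pentakis-OTBS)
Conditions: Dess–Martin periodinane, NaHCO3, CH2Cl2, 0 °C → rt
Reagents that add atoms: none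
Why: Dess–Martin oxidation gives the β-silyloxy aldehyde without β-elimination under the buffered conditions.

Step 23
Reactants: 36 (S)-4-benzyloxazolidin-2-one
Product: 37 (S)-4-benzyl-3-butanoyloxazolidin-2-one
Conditions: nBuLi, THF, −78 °C; butanoyl chloride, −78 → 0 °C
Reagents that add atoms: butanoyl chloride, CCCC(=O)Cl
Why: N-Acylation of the lithiated oxazolidinone with the acid chloride gives the imide, and the stereocentre of the auxiliary is not affected.

Step 24
Reactants: 35 C3–C17 iodoalkene aldehyde; 37 (S)-4-benzyl-3-butanoyloxazolidin-2-one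
Product: 39 C1–C17 aldol imide (2-Et; 3-OH; 5,9,11,13,15-pentakis-OTBS; 2,3-syn), via boron enolate 38 (not isolated)
Conditions: 37 (1.5 equiv), Bu2BOTf, iPr2NEt, CH2Cl2, −78 → 0 °C; 35, −78 → 0 °C; pH 7 buffer, MeOH, 30% H2O2, 0 °C
Reagents that add atoms: none
Why: Evans syn-aldol reaction, in which the Z boron enolate reacts through a Zimmerman–Traxler chair where the benzyl group of the auxiliary shields one enolate face, which sets 2S and 3R (2,3-syn) under reagent control and overrides the remote C5 silyl ether.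

Step 25
Reactants: 39 C1–C17 aldol imide
Product: 40 C1–C17 imide (3,5,9,11,13,15-hexakis-OTBS)
Conditions: TBSOTf, 2,6-lutidine, CH2Cl2, −78 → 0 °C
Reagents that add atoms: tert-butyldimethylsilyl triflate, CC(C)(C)[Si](C)(C)OS(=O)(=O)C(F)(F)F
Why: Silylation of the hindered C3 alcohol with the silyl triflate protects the last free hydroxyl group and prevents retro-aldol cleavage in the following hydrolysis.

Step 26
Reactants: 40 C1–C17 imide
Product: 42 C1–C17 iodoalkene carboxylic acid (3,5,9,11,13,15-hexakis-OTBS), via peroxy acid 41 (not isolated)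
Conditions: LiOH, 30% H2O2, THF/H2O, 0 °C → rt; aq. Na2SO3; 1 M HCl to pH 3
Reagents that add atoms: hydrogen peroxide (as LiOOH), OO
Why: Hydroperoxide attacks the exocyclic imide carbonyl selectively, the peroxy acid is reduced by sulfite to the carboxylic acid, and the mild conditions should leave C2 and the iodoalkene unchanged.

Step 27
Reactants: 43 (2R,3R)-2,3-dimethyloxirane
Product: 44 (2R,3R)-3-methylpent-4-yn-2-ol
Conditions: lithium acetylide·ethylenediamine, DMSO, rt
Reagents that add atoms: lithium acetylide ethylenediamine complex, [Li+].[C-]#C.NCCN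
Why: SN2 opening of the C2-symmetric trans-epoxide by acetylide with inversion at the attacked carbon gives the 26R,27R (syn) pair, and both epoxide carbons give the same product.

Step 28
Reactants: 44 (2R,3R)-3-methylpent-4-yn-2-ol
Product: 45 (2R,3R,4E)-3-methyl-5-(tributylstannyl)pent-4-en-2-ol
Conditions: Bu3SnH, PdCl2(PPh3)2 (2 mol%), THF, 0 °C
Reagents that add atoms: tributyltin hydride, CCCC[SnH](CCCC)CCCC
Why: Palladium-catalysed hydrostannation adds tin and hydrogen syn across the terminal alkyne with tin at the terminal carbon, which the branched propargylic carbon favours, and gives the E-alkenylstannane.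

Step 29
Reactants: 46 glutaconaldehyde potassium salt
Product: 47 (2E,4E)-5-bromopenta-2,4-dienal
Conditions: PPh3, Br2, CH2Cl2, 0 °C; 46, 0 °C → rt
Reagents that add atoms: triphenylphosphine dibromide (from PPh3 and Br2), BrP(Br)(c1ccccc1)(c1ccccc1)c1ccccc1
Why: O-Phosphonium activation of the enolate oxygen and addition–elimination of bromide converts the vinylogous carboxylate into the bromodienal, which equilibrates to the E,E isomer.

Step 30
Reactants: 45 (2R,3R,4E)-3-methyl-5-(tributylstannyl)pent-4-en-2-ol; 47 (2E,4E)-5-bromopenta-2,4-dienal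
Product: 48 (2E,4E,6E,8R,9R)-9-hydroxy-8-methyldeca-2,4,6-trienal
Conditions: PdCl2(MeCN)2 (5 mol%), DMF, rt, dark
Reagents that add atoms: none
Why: Stille coupling joins the alkenylstannane and the dienyl bromide with retention of both alkene geometries and tolerates the free alcohol and the aldehyde.

Step 31
Reactants: 48 (2E,4E,6E,8R,9R)-9-hydroxy-8-methyldeca-2,4,6-trienal
Product: 49 (2R,3R,4E,6E,8E,10E)-3-methyl-11-(4,4,5,5-tetramethyl-1,3,2-dioxaborolan-2-yl)undeca-4,6,8,10-tetraen-2-ol (C18–C28)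
Conditions: CrCl2, LiI, Cl2CHBpin, THF, rt, dark
Reagents that add atoms: 2-(dichloromethyl)-4,4,5,5-tetramethyl-1,3,2-dioxaborolane, ClC(Cl)B1OC(C)(C)C(C)(C)O1
Why: Chromium-mediated borylative olefination of Takai type, in which the geminal dichromium species from CrCl2, LiI and the dichloromethylboronate adds to the aldehyde and eliminates to the E-alkenylboronate without touching the alcohol or the existing alkenes.

Step 32
Reactants: 42 C1–C17 iodoalkene carboxylic acid; 49 C18–C28 tetraenylboronate alcohol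
Product: 51 seco ester (C1–O–C27 ester; C17 iodoalkene; C18 boronate; 3,5,9,11,13,15-hexakis-OTBS), via mixed anhydride 50 (not isolated)
Conditions: 2,4,6-trichlorobenzoyl chloride, Et3N, THF, rt; 49 (1.5 equiv), DMAP, toluene, rt, dark
Reagents that add atoms: none
Why: Yamaguchi esterification, in which the mixed anhydride is acylated onto the hindered C27 alcohol under DMAP catalysis at room temperature, conditions under which C2 should not epimerise and the boronate is stable.

Step 33
Reactants: 51 seco ester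
Product: 52 hexakis-TBS macrolide (28-membered pentaene lactone; 3,5,9,11,13,15-hexakis-OTBS)
Conditions: Pd(PPh3)4 (20 mol%), TlOEt, THF/H2O 3:1, rt, 1 mM, dark
Reagents that add atoms: none
Why: Suzuki–Miyaura macrocyclisation, in which oxidative addition of the C17–iodine bond to zerovalent palladium, thallium-accelerated transmetalation of the tetraenylboronate and reductive elimination form the C17–C18 bond with retention of both alkene geometries and close the 28-membered ring under high dilution.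

Step 34
Reactants: 52 hexakis-TBS macrolide
Product: 53 target macrolide CNP0382847.1
Conditions: HF·pyridine, pyridine, THF, 0 °C → rt, dark
Reagents that add atoms: none
Why: Buffered HF·pyridine cleaves the six secondary silyl ethers by fluoride attack at silicon, while the lactone, the allylic C15 carbinol and the pentaene should survive the buffered medium.

**Compound list**

1 | propane-1,3-diol | OCCCO | starting material
2 | 3-[(4-methoxybenzyl)oxy]propan-1-ol | COc1ccc(COCCCO)cc1 | intermediate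
3 | 3-[(4-methoxybenzyl)oxy]propanal (aldehyde X, C3–C5) | COc1ccc(COCCC=O)cc1 | intermediate
4 | ethane-1,2-diol | OCCO | starting material
5 | 2-hydroxyethyl pivalate | CC(C)(C)C(=O)OCCO | intermediate
6 | 2-oxoethyl pivalate | CC(C)(C)C(=O)OCC=O | intermediate
7 | (Z)-but-2-ene | C/C=C\C | starting material
8 | (Z)-but-2-enylpotassium | C/C=C\[CH2-].[K+] | intermediate (not isolated)
9 | (Z)-crotylbis(isopinocampheyl)borane, Ipc from (+)-α-pinene | C/C=C\CB([C@@H]1C[C@@H]2C[C@@H](C2(C)C)[C@H]1C)[C@@H]1C[C@@H]2C[C@@H](C2(C)C)[C@H]1C | intermediate (not isolated)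
10 | (2S,3R)-2-hydroxy-3-methylpent-4-en-1-yl pivalate (C13–C16, 14,15-syn) | CC(C)(C)C(=O)OC[C@@H](O)[C@H](C)C=C | intermediate
11 | (2S,3R)-2-[(tert-butyldimethylsilyl)oxy]-3-methylpent-4-en-1-yl pivalate | CC(C)(C)C(=O)OC[C@@H](O[Si](C)(C)C(C)(C)C)[C@H](C)C=C | intermediate
12 | ozonide (1,2,4-trioxolane) of 11 | CC(C)(C)C(=O)OC[C@@H](O[Si](C)(C)C(C)(C)C)[C@H](C)C1OCOO1 | intermediate (not isolated)
13 | (2S,3S)-2-[(tert-butyldimethylsilyl)oxy]-3-methyl-4-oxobutyl pivalate (C13 aldehyde) | CC(C)(C)C(=O)OC[C@@H](O[Si](C)(C)C(C)(C)C)[C@H](C)C=O | intermediate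
14 | (2S,3R,4R)-2-[(tert-butyldimethylsilyl)oxy]-4-hydroxy-3-methylhept-6-en-1-yl pivalate (13-OH, 13,14-anti) | CC(C)(C)C(=O)OC[C@@H](O[Si](C)(C)C(C)(C)C)[C@H](C)[C@H](O)CC=C | intermediate
15 | C11–C16 alkene, 16-OPiv, 13,15-bis-OTBS, 14-Me | CC(C)(C)C(=O)OC[C@@H](O[Si](C)(C)C(C)(C)C)[C@H](C)[C@H](O[Si](C)(C)C(C)(C)C)CC=C | intermediate
16 | ozonide (1,2,4-trioxolane) of 15 | CC(C)(C)C(=O)OC[C@@H](O[Si](C)(C)C(C)(C)C)[C@H](C)[C@H](O[Si](C)(C)C(C)(C)C)CC1OCOO1 | intermediate (not isolated)
17 | C11–C16 aldehyde, 16-OPiv, 13,15-bis-OTBS, 14-Me | CC(C)(C)C(=O)OC[C@@H](O[Si](C)(C)C(C)(C)C)[C@H](C)[C@H](O[Si](C)(C)C(C)(C)C)CC=O | intermediate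
18 | C9–C16 homoallylic alcohol, 11-OH (11,13-anti), 13,15-bis-OTBS, 16-OPiv | CC(C)(C)C(=O)OC[C@@H](O[Si](C)(C)C(C)(C)C)[C@H](C)[C@H](O[Si](C)(C)C(C)(C)C)C[C@@H](O)CC=C | intermediate
19 | C9–C16 alkene, 11,13,15-tris-OTBS, 16-OPiv | CC(C)(C)C(=O)OC[C@@H](O[Si](C)(C)C(C)(C)C)[C@H](C)[C@H](O[Si](C)(C)C(C)(C)C)C[C@@H](O[Si](C)(C)C(C)(C)C)CC=C | intermediate
20 | ozonide (1,2,4-trioxolane) of 19 | CC(C)(C)C(=O)OC[C@@H](O[Si](C)(C)C(C)(C)C)[C@H](C)[C@H](O[Si](C)(C)C(C)(C)C)C[C@@H](O[Si](C)(C)C(C)(C)C)CC1OCOO1 | intermediate (not isolated)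
21 | aldehyde Y (C9–C16), 11,13,15-tris-OTBS, 14-Me, 16-OPiv | CC(C)(C)C(=O)OC[C@@H](O[Si](C)(C)C(C)(C)C)[C@H](C)[C@H](O[Si](C)(C)C(C)(C)C)C[C@@H](O[Si](C)(C)C(C)(C)C)CC=O | intermediate
22 | 3-bromoprop-1-yne (propargyl bromide) | C#CCBr | starting material
23 | allenylmagnesium bromide | C=C=C[Mg]Br | intermediate (not isolated)
24 | allenylboronic acid | C=C=CB(O)O | intermediate (not isolated)
25 | 5,5-dimethyl-2-(propa-1,2-dien-1-yl)-1,3,2-dioxaborinane (C6–C8) | C=C=CB1OCC(C)(C)CO1 | intermediate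
26 | (E)-[3-(5,5-dimethyl-1,3,2-dioxaborinan-2-yl)allyl]bis(isopinocampheyl)borane, Ipc from (+)-α-pinene | CC1(C)COB(/C=C/CB([C@@H]2C[C@@H]3C[C@@H](C3(C)C)[C@H]2C)[C@@H]2C[C@@H]3C[C@@H](C3(C)C)[C@H]2C)OC1 | intermediate (not isolated)
27 | C3–C8 allylboronate, 5-O-B(dIpc)2, 6-(5,5-dimethyl-1,3,2-dioxaborinan-2-yl) (5,6-anti), C7=C8, 3-OPMB | C=C[C@H](B1OCC(C)(C)CO1)[C@@H](CCOCc1ccc(OC)cc1)OB([C@@H]1C[C@@H]2C[C@@H](C2(C)C)[C@H]1C)[C@@H]1C[C@@H]2C[C@@H](C2(C)C)[C@H]1C | intermediate (not isolated)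
28 | C3–C16 (6E)-ene-5,9-diol (5,9-anti), 11,13,15-tris-OTBS, 14-Me, 16-OPiv, 3-OPMB | CC(C)(C)C(=O)OC[C@@H](O[Si](C)(C)C(C)(C)C)[C@H](C)[C@H](O[Si](C)(C)C(C)(C)C)C[C@@H](O[Si](C)(C)C(C)(C)C)C[C@@H](O)C/C=C/[C@H](O)CCOCc1ccc(OC)cc1 | intermediate
29 | C3–C16 5,9-diol (saturated C6–C8) | CC(C)(C)C(=O)OC[C@@H](O[Si](C)(C)C(C)(C)C)[C@H](C)[C@H](O[Si](C)(C)C(C)(C)C)C[C@@H](O[Si](C)(C)C(C)(C)C)C[C@@H](O)CCC[C@H](O)CCOCc1ccc(OC)cc1 | intermediate
30 | C3–C16 pivalate, 5,9,11,13,15-pentakis-OTBS, 3-OPMB | CC(C)(C)C(=O)OC[C@@H](O[Si](C)(C)C(C)(C)C)[C@H](C)[C@H](O[Si](C)(C)C(C)(C)C)C[C@@H](O[Si](C)(C)C(C)(C)C)C[C@@H](O[Si](C)(C)C(C)(C)C)CCC[C@H](O[Si](C)(C)C(C)(C)C)CCOCc1ccc(OC)cc1 | intermediate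
31 | C3–C16 primary alcohol (16-OH) | OC[C@@H](O[Si](C)(C)C(C)(C)C)[C@H](C)[C@H](O[Si](C)(C)C(C)(C)C)C[C@@H](O[Si](C)(C)C(C)(C)C)C[C@@H](O[Si](C)(C)C(C)(C)C)CCC[C@H](O[Si](C)(C)C(C)(C)C)CCOCc1ccc(OC)cc1 | intermediate
32 | C3–C16 aldehyde (C16 aldehyde) | O=C[C@@H](O[Si](C)(C)C(C)(C)C)[C@H](C)[C@H](O[Si](C)(C)C(C)(C)C)C[C@@H](O[Si](C)(C)C(C)(C)C)C[C@@H](O[Si](C)(C)C(C)(C)C)CCC[C@H](O[Si](C)(C)C(C)(C)C)CCOCc1ccc(OC)cc1 | intermediate
33 | C3–C17 (16E)-iodoalkene, 3-OPMB | I/C=C/[C@@H](O[Si](C)(C)C(C)(C)C)[C@H](C)[C@H](O[Si](C)(C)C(C)(C)C)C[C@@H](O[Si](C)(C)C(C)(C)C)C[C@@H](O[Si](C)(C)C(C)(C)C)CCC[C@H](O[Si](C)(C)C(C)(C)C)CCOCc1ccc(OC)cc1 | intermediate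
34 | C3–C17 iodoalkene, 3-OH | I/C=C/[C@@H](O[Si](C)(C)C(C)(C)C)[C@H](C)[C@H](O[Si](C)(C)C(C)(C)C)C[C@@H](O[Si](C)(C)C(C)(C)C)C[C@@H](O[Si](C)(C)C(C)(C)C)CCC[C@H](O[Si](C)(C)C(C)(C)C)CCO | intermediate
35 | C3–C17 iodoalkene, C3 aldehyde | I/C=C/[C@@H](O[Si](C)(C)C(C)(C)C)[C@H](C)[C@H](O[Si](C)(C)C(C)(C)C)C[C@@H](O[Si](C)(C)C(C)(C)C)C[C@@H](O[Si](C)(C)C(C)(C)C)CCC[C@H](O[Si](C)(C)C(C)(C)C)CC=O | intermediate
36 | (S)-4-benzyloxazolidin-2-one | O=C1N[C@@H](Cc2ccccc2)CO1 | starting material
37 | (S)-4-benzyl-3-butanoyloxazolidin-2-one | CCCC(=O)N1[C@@H](Cc2ccccc2)COC1=O | intermediate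
38 | (Z)-dibutylboron enolate of 37 | CC/C=C(\OB(CCCC)CCCC)N1[C@@H](Cc2ccccc2)COC1=O | intermediate (not isolated)
39 | C1–C17 aldol imide, (2S,3R), 3-OH, 5,9,11,13,15-pentakis-OTBS | I/C=C/[C@@H](O[Si](C)(C)C(C)(C)C)[C@H](C)[C@H](O[Si](C)(C)C(C)(C)C)C[C@@H](O[Si](C)(C)C(C)(C)C)C[C@@H](O[Si](C)(C)C(C)(C)C)CCC[C@H](O[Si](C)(C)C(C)(C)C)C[C@@H](O)[C@H](CC)C(=O)N1[C@@H](Cc2ccccc2)COC1=O | intermediate
40 | C1–C17 imide, 3,5,9,11,13,15-hexakis-OTBS | I/C=C/[C@@H](O[Si](C)(C)C(C)(C)C)[C@H](C)[C@H](O[Si](C)(C)C(C)(C)C)C[C@@H](O[Si](C)(C)C(C)(C)C)C[C@@H](O[Si](C)(C)C(C)(C)C)CCC[C@H](O[Si](C)(C)C(C)(C)C)C[C@@H](O[Si](C)(C)C(C)(C)C)[C@H](CC)C(=O)N1[C@@H](Cc2ccccc2)COC1=O | intermediate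
41 | C1–C17 peroxy acid | I/C=C/[C@@H](O[Si](C)(C)C(C)(C)C)[C@H](C)[C@H](O[Si](C)(C)C(C)(C)C)C[C@@H](O[Si](C)(C)C(C)(C)C)C[C@@H](O[Si](C)(C)C(C)(C)C)CCC[C@H](O[Si](C)(C)C(C)(C)C)C[C@@H](O[Si](C)(C)C(C)(C)C)[C@H](CC)C(=O)OO | intermediate (not isolated)
42 | C1–C17 iodoalkene carboxylic acid, hexakis-OTBS | I/C=C/[C@@H](O[Si](C)(C)C(C)(C)C)[C@H](C)[C@H](O[Si](C)(C)C(C)(C)C)C[C@@H](O[Si](C)(C)C(C)(C)C)C[C@@H](O[Si](C)(C)C(C)(C)C)CCC[C@H](O[Si](C)(C)C(C)(C)C)C[C@@H](O[Si](C)(C)C(C)(C)C)[C@H](CC)C(O)=O | intermediate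
43 | (2R,3R)-2,3-dimethyloxirane | C[C@H]1O[C@@H]1C | starting material
44 | (2R,3R)-3-methylpent-4-yn-2-ol | C[C@@H](O)[C@H](C)C#C | intermediate
45 | (2R,3R,4E)-3-methyl-5-(tributylstannyl)pent-4-en-2-ol | C[C@@H](O)[C@H](C)/C=C/[Sn](CCCC)(CCCC)CCCC | intermediate
46 | glutaconaldehyde potassium salt | [K+].[O-]/C=C/C=C/C=O | starting material
47 | (2E,4E)-5-bromopenta-2,4-dienal | O=C/C=C/C=C/Br | intermediate
48 | (2E,4E,6E,8R,9R)-9-hydroxy-8-methyldeca-2,4,6-trienal | C[C@@H](O)[C@H](C)/C=C/C=C/C=C/C=O | intermediate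
49 | (2R,3R,4E,6E,8E,10E)-3-methyl-11-(4,4,5,5-tetramethyl-1,3,2-dioxaborolan-2-yl)undeca-4,6,8,10-tetraen-2-ol | C[C@@H](O)[C@H](C)/C=C/C=C/C=C/C=C/B1OC(C)(C)C(C)(C)O1 | intermediate
50 | mixed anhydride of 42 with 2,4,6-trichlorobenzoic acid | I/C=C/[C@@H](O[Si](C)(C)C(C)(C)C)[C@H](C)[C@H](O[Si](C)(C)C(C)(C)C)C[C@@H](O[Si](C)(C)C(C)(C)C)C[C@@H](O[Si](C)(C)C(C)(C)C)CCC[C@H](O[Si](C)(C)C(C)(C)C)C[C@@H](O[Si](C)(C)C(C)(C)C)[C@H](CC)C(=O)OC(=O)c1c(Cl)cc(Cl)cc1Cl | intermediate (not isolated)
51 | seco ester: C1 acid of 42 esterified with the C27 hydroxyl of 49 | I/C=C/[C@@H](O[Si](C)(C)C(C)(C)C)[C@H](C)[C@H](O[Si](C)(C)C(C)(C)C)C[C@@H](O[Si](C)(C)C(C)(C)C)C[C@@H](O[Si](C)(C)C(C)(C)C)CCC[C@H](O[Si](C)(C)C(C)(C)C)C[C@@H](O[Si](C)(C)C(C)(C)C)[C@H](CC)C(=O)O[C@H](C)[C@H](C)/C=C/C=C/C=C/C=C/B1OC(C)(C)C(C)(C)O1 | intermediate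
52 | hexakis-TBS ether of the target macrolide | CC[C@@H]1C(=O)O[C@H](C)[C@H](C)/C=C/C=C/C=C/C=C/C=C/[C@@H](O[Si](C)(C)C(C)(C)C)[C@H](C)[C@H](O[Si](C)(C)C(C)(C)C)C[C@@H](O[Si](C)(C)C(C)(C)C)C[C@@H](O[Si](C)(C)C(C)(C)C)CCC[C@H](O[Si](C)(C)C(C)(C)C)C[C@H]1O[Si](C)(C)C(C)(C)C | intermediate
53 | CNP0382847.1, (2S,3R,5S,9S,11S,13R,14R,15R,26R,27R)-2-ethyl-3,5,9,11,13,15-hexahydroxy-14,26-dimethyl-octacosa-16E,18E,20E,22E,24E-pentaen-27-olide | CC[C@@H]1C(=O)O[C@H](C)[C@H](C)/C=C/C=C/C=C/C=C/C=C/[C@@H](O)[C@H](C)[C@H](O)C[C@@H](O)C[C@@H](O)CCC[C@H](O)C[C@H]1O | target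

**Step count and risks**

Total step count: 34.
Longest linear sequence: 25 steps (4 → 6 → 21 → 28 → 35 → 42 → 51 → 53; steps 3–13, 15–22, 24–26, 32–34).

Steps most likely to fail:

1. Step 15 (double allylboration). What may go wrong: incomplete equilibration of the γ-boryl allylborane to the E isomer, a second addition of aldehyde 3 to the allylboronate, or erosion of the E and 1,5-anti selectivity in the slow second allylboration with the hindered aldehyde 21. The fallback sets out from 3 and 21 and comes back at 28. Aldehyde 3 is treated with vinylmagnesium bromide (THF, −78 °C) to give racemic 5-[(4-methoxybenzyl)oxy]pent-1-en-3-ol F1, which Dess–Martin oxidation turns into 5-[(4-methoxybenzyl)oxy]pent-1-en-3-one F2. Aldehyde 21 is allylated with (dIpc)2B-allyl (Et2O, −78 °C) to the 9S homoallylic alcohol F3. Cross-metathesis of F3 with excess F2 (second-generation Hoveyda–Grubbs catalyst, CH2Cl2, 40 °C) should give the (E)-enone F4. Corey–Bakshi–Shibata reduction of F4 ((S)-2-methyl-CBS-oxazaborolidine, catecholborane, toluene, −78 °C) should set the C5 carbinol by reagent control and deliver 28.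

2. Step 33 (macrocyclisation). What may go wrong: oligomerisation in competition with ring closure, protodeboronation of the tetraenylboronate, or isomerisation of the polyene during a slow closure. The fallback sets out from 42 and 49 and comes back at 52. The two are first joined intermolecularly by Suzuki–Miyaura coupling (Pd(PPh3)4, TlOEt, THF/H2O, rt) to the pentaene seco acid F5. F5 is activated as its 2,4,6-trichlorobenzoyl mixed anhydride F6 (2,4,6-trichlorobenzoyl chloride, Et3N, THF) and added slowly to DMAP in toluene at rt to 40 °C, so that Yamaguchi macrolactonisation at the C27 hydroxyl closes the ring to 52.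

3. Step 34 (global desilylation). What may go wrong: ionisation of the C15 allylic silyl ether or carbinol next to the pentaene during the long exposure to HF, incomplete cleavage of the hindered silyl ethers, or acyl migration of the lactone. The fallback sets out from 51 and comes back at 53. The six silyl ethers are removed before the pentaene exists (HF·pyridine, pyridine, THF), when C15 is allylic only to an iodoalkene, to give the hexaol seco ester F7. F7 is then cyclised by Suzuki–Miyaura coupling under weakly basic high-dilution conditions (Pd(PPh3)4, Tl2CO3, THF/H2O, rt), kept brief to limit lactonisation onto the free C5 hydroxyl, to give 53 directly.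

**Further compounds**

F1 | step 15 | rac-5-[(4-methoxybenzyl)oxy]pent-1-en-3-ol | C=CC(O)CCOCc1ccc(OC)cc1
F2 | step 15 | 5-[(4-methoxybenzyl)oxy]pent-1-en-3-one | C=CC(=O)CCOCc1ccc(OC)cc1
F3 | step 15 | C7–C16 homoallylic alcohol from 21 (9-OH, 9S; 11,13,15-tris-OTBS; 16-OPiv) | CC(C)(C)C(=O)OC[C@@H](O[Si](C)(C)C(C)(C)C)[C@H](C)[C@H](O[Si](C)(C)C(C)(C)C)C[C@@H](O[Si](C)(C)C(C)(C)C)C[C@@H](O)CC=C
F4 | step 15 | C3–C16 (6E)-en-5-one with 9-OH | CC(C)(C)C(=O)OC[C@@H](O[Si](C)(C)C(C)(C)C)[C@H](C)[C@H](O[Si](C)(C)C(C)(C)C)C[C@@H](O[Si](C)(C)C(C)(C)C)C[C@@H](O)C/C=C/C(=O)CCOCc1ccc(OC)cc1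
F5 | step 33 | pentaene seco acid (C1 acid, 27-OH, hexakis-OTBS) | C[C@@H](O)[C@H](C)/C=C/C=C/C=C/C=C/C=C/[C@@H](O[Si](C)(C)C(C)(C)C)[C@H](C)[C@H](O[Si](C)(C)C(C)(C)C)C[C@@H](O[Si](C)(C)C(C)(C)C)C[C@@H](O[Si](C)(C)C(C)(C)C)CCC[C@H](O[Si](C)(C)C(C)(C)C)C[C@@H](O[Si](C)(C)C(C)(C)C)[C@H](CC)C(O)=O
F6 | step 33 | 2,4,6-trichlorobenzoyl mixed anhydride of F5 | C[C@@H](O)[C@H](C)/C=C/C=C/C=C/C=C/C=C/[C@@H](O[Si](C)(C)C(C)(C)C)[C@H](C)[C@H](O[Si](C)(C)C(C)(C)C)C[C@@H](O[Si](C)(C)C(C)(C)C)C[C@@H](O[Si](C)(C)C(C)(C)C)CCC[C@H](O[Si](C)(C)C(C)(C)C)C[C@@H](O[Si](C)(C)C(C)(C)C)[C@H](CC)C(=O)OC(=O)c1c(Cl)cc(Cl)cc1Cl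
F7 | step 34 | hexaol seco ester (C17 iodoalkene, C18 boronate, free 3,5,9,11,13,15-hydroxyls) | I/C=C/[C@@H](O)[C@H](C)[C@H](O)C[C@@H](O)C[C@@H](O)CCC[C@H](O)C[C@@H](O)[C@H](CC)C(=O)O[C@H](C)[C@H](C)/C=C/C=C/C=C/C=C/B1OC(C)(C)C(C)(C)O1
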